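The numbers in the tables were computed from invented constants; the scatter is artificial.

The time of a reading is what the forecaster trusts and what I would drop, and the flask we argue over repeats the noon run.

- noon: starting complex 0.10 M; incoming ligand 2 equiv (fed, over 40 s); the very flask that is asked about, followed so far
- flask: starting complex 0.10 M; incoming ligand 2.00 equiv (fed, over 40 s); time 12 min

noon run (percent of the starting complex charged)

| time / min | complex with two exchanged / % | starting complex / % |
|---|---|---|
| 0.250 | 3 | 92 |
| 0.417 | 6 | 77 |
| 0.667 | 17 | 55 |
| 1.00 | 22 | 36 |
| 1.50 | 22 | 27 |
| 2.50 | 16 | 11 |

(readings scatter by 1.5 percentage points)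

1. when, up to 12 min, the flask holds most complex with two exchanged
2. the amount of complex with two exchanged, in percent of the starting complex charged, at that time
3. earliest time at which at least nineteen twentieths of that best amount are there, in min
4. latest time at which they still are, in min

My view: let x be the fraction of starting complex left and B the fraction of complex with two exchanged, let both be lost by reaction with incoming ligand, and let what x loses arrive as B. Dividing the two rates cancels the ligand and its feed, and integrating gives B = (x^s − x)/(1 − s), a curve with no clock in it. At s = 2 this is B = x(1 − x), so as a rough inversion I take s ≈ 1 + x(1 − x)/B, and the reading at 1.00 min gives s = 2.05, the selectivity factor: the loss constant of B over that of x. The crest stands where B/x equals 1/s, at x = s^(1/(1 − s)) = 50.5%, and holds x/s = 24.6%. Interpolating B/x between the noon readings puts that at 0.865 min.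

The forecast stays on the clock: “Two equal readings either side suggest a crest”, so 23% at 1.25 min, with the window from 0.93 min to 1.7 min. That is later and lower than my reckoning.

The flask gives 22.6% at 1.04 min, with the window from 0.830 min to 1.39 min. The crest lies between our times , but the forecast's amount stands nearer, and my crest overshoots by 2 percentage points. My curve stays close near the reading that gave s, which makes this no check: at the best time it gives 22.8% against 22.6%, while at the end of the feed it gives 24.3% against 17.3%.

    complex with three exchanged + incoming ligand ⇌ leaving ligand + complex with four exchanged (K = 0.260, k = 0.0112 M⁻¹ s⁻¹)
    complex with two exchanged + incoming ligand → over-reaction product (k = 0.00914 M⁻¹ s⁻¹)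
    complex with one exchanged → side product (k = 0.0138 s⁻¹)
    starting complex + incoming ligand ⇌ leaving ligand + complex with one exchanged (K = 6.77, k = 0.190 M⁻¹ s⁻¹)
    complex with one exchanged + incoming ligand ⇌ leaving ligand + complex with two exchanged (K = 1.78, k = 0.679 M⁻¹ s⁻¹)
    complex with two exchanged + incoming ligand ⇌ leaving ligand + complex with three exchanged (K = 1.48, k = 0.167 M⁻¹ s⁻¹)

Taken alone, with the whole charge counted, the forward exchange onward has a half-life for complex with two exchanged of 0.35 min, shorter than the 6.3 min of the over-reaction. At 12.0 min in this flask the over-reaction uses it at 0.055 of that forward rate.

For a neighbour flask with 8.00 equiv of incoming ligand, the curve has no dose in it, so s again gives a crest of 24.6%. The simulated neighbour reaches 32.2%, 7.6 points above that.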